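**Plan**

- Numbering: butenolide O1, C2(=O), C3, C4 (bears ring B), C5, exocyclic C6 (bears ring A). Retrosynthesis cuts first the ring O1–C5 bond, leading back to the cis-configured dienoic acid 13. It then cuts the styrenic alkene of 13 by closing a temporary δ-lactone (11/10), then the lactone's C5–C6 and acyl C–O bonds (vinylogous aldol of 5 with 7), then the C=C of crotonate 5 (olefination of ketone 2).
- Forward: MOM protection of both building blocks, Horner–Wadsworth–Emmons olefination, dienolate aldol/lactonisation to the temporary dihydropyranone, MOM removal, base-induced opening to the seco-acid, anodic oxidative closure of the butenolide.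
- Enabling feature: the free 4-OH of ring A is para to C6, so two-electron oxidation of that phenol makes C5 electrophilic (extended p-quinone methide) exactly where the carboxyl oxygen must bond. The 3,5-bromines block both ortho positions.
- Stereochemistry: the target has no stereocentre. The cis relation of carboxyl and styryl carbon is inherited from the δ-lactone ring. The Z exocyclic alkene arises under thermodynamic control when the quinone methide tautomerises (ring A turns away from ring B).
- Helpers removed: MOM ethers (step 5), δ-lactone ring (step 6).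

Key step: step 7

Remark: the single stereocentre of lactones 10 and 11 and of intermediate 14 is carried as the racemate, because it is erased before the target.

**Step 1**
Reactants: 1 1-(3,5-dibromo-4-hydroxyphenyl)ethan-1-one
Product: 2 1-[3,5-dibromo-4-(methoxymethoxy)phenyl]ethan-1-one
Conditions: MOMCl, iPr2NEt, CH2Cl2, 0 °C to rt
Reagents that add atoms: chloromethyl methyl ether (MOMCl), COCCl
Why: MOM ether formation on the acidic 2,6-dibromophenol masks a phenol whose anion would otherwise deactivate the ketone towards olefination and consume base later.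

**Step 2**
Reactants: 2 1-[3,5-dibromo-4-(methoxymethoxy)phenyl]ethan-1-one; 3 triethyl phosphonoacetate
Product: 5 ethyl (2E)-3-[3,5-dibromo-4-(methoxymethoxy)phenyl]but-2-enoate, via sodium phosphonoacetate carbanion 4 (not isolated)
Conditions: NaH, THF, 0 °C; then 2, 0 °C to reflux
Reagents that add atoms: none
Why: Horner–Wadsworth–Emmons olefination of the electron-poor aryl methyl ketone should favour the E enoate, and the geometry is immaterial because both isomers give the same dienolate in step 4.

**Step 3**
Reactants: 6 3,5-dibromo-4-hydroxybenzaldehyde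
Product: 7 3,5-dibromo-4-(methoxymethoxy)benzaldehyde
Conditions: MOMCl, iPr2NEt, CH2Cl2, 0 °C to rt
Reagents that add atoms: chloromethyl methyl ether (MOMCl), COCCl
Why: MOM ether formation keeps the aldehyde electrophilic, since a para phenolate would turn it into an unreactive vinylogous carboxylate under the basic conditions of step 4.

**Step 4**
Reactants: 5 ethyl (2E)-3-[3,5-dibromo-4-(methoxymethoxy)phenyl]but-2-enoate; 7 3,5-dibromo-4-(methoxymethoxy)benzaldehyde
Product: 10 rac-4,6-bis[3,5-dibromo-4-(methoxymethoxy)phenyl]-5,6-dihydro-2H-pyran-2-one, via lithium dienolate 8 (not isolated), via lithium aldolate 9 (not isolated)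
Conditions: LiN(iPr)2, THF, −78 °C; then 7, −78 °C to rt; AcOH quench at 0 °C
Reagents that add atoms: none
Why: Vinylogous aldol addition then lactonisation: γ-deprotonation of 5 gives dienolate 8, which should add to the non-enolisable aldehyde through its unhindered γ-carbon (α-adducts revert by retro-aldol on warming), and only aldolate 9 with alkoxide and ester cis closes irreversibly to the δ-lactone, whose stereocentre forms as a racemate.

**Step 5**
Reactants: 10 rac-4,6-bis[3,5-dibromo-4-(methoxymethoxy)phenyl]-5,6-dihydro-2H-pyran-2-one
Product: 11 rac-4,6-bis(3,5-dibromo-4-hydroxyphenyl)-5,6-dihydro-2H-pyran-2-one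
Conditions: 3 M HCl, THF, 50 °C
Reagents that add atoms: none
Why: Acid-catalysed hydrolysis of the two phenolic MOM acetals is placed here because the conjugated δ-lactone and the aryl bromides tolerate aqueous acid, whereas the later dienoic acid carries an acid-sensitive hydroxystyrene.

**Step 6**
Reactants: 11 rac-4,6-bis(3,5-dibromo-4-hydroxyphenyl)-5,6-dihydro-2H-pyran-2-one
Product: 13 (2E,4E)-3,5-bis(3,5-dibromo-4-hydroxyphenyl)penta-2,4-dienoic acid, via tripotassium salt 12 (not isolated)
Conditions: KOtBu (excess), THF/DMSO, 0 °C to rt, under Ar; then cold 1 M HCl to pH 3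
Reagents that add atoms: none
Why: Base-induced eliminative opening of a 5,6-dihydro-2H-pyran-2-one (E1cB, here assisted by 1,6-elimination from the para phenolate) is a known route to cis-configured dienoic acids: the carboxylate leaves from benzylic C6, the endocyclic alkene keeps carboxyl and the new styryl group cis (2E by the sequence rules), and the new styrenic alkene should form as the more stable E isomer.

**Step 7**
Reactants: 13 (2E,4E)-3,5-bis(3,5-dibromo-4-hydroxyphenyl)penta-2,4-dienoic acid
Product: 15 rubrolide A [(5Z)-4-(3,5-dibromo-4-hydroxyphenyl)-5-(3,5-dibromo-4-hydroxybenzylidene)furan-2(5H)-one], via quinone methide lactone 14 (not isolated)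
Conditions: undivided cell, graphite anode, Pt cathode, constant current, about 2.1 F/mol, Bu4NBF4, 2,6-lutidine, MeCN/HFIP, dilute, rt, under Ar
Reagents that add atoms: none
Why: Proposed new method: anodic two-electron oxidation of the styryl-conjugated phenol of 13 should give a phenoxonium ion that is an extended p-quinone methide cation with its positive charge on C4 of the acid; the cis-held carboxylate captures C4 to give quinone methide lactone 14, and base-mediated loss of the acidic ring C5–H of 14 rearomatises the phenol and creates the exocyclic alkene, while the protons are reduced to H2 at the cathode. The closest known reaction types are the oxidative spirolactonisation of 3-(4-hydroxyphenyl)propanoic acids by PhI(OAc)2 or at an anode, the anodic generation of p-quinone methides from 4-alkenyl- and 4-alkylphenols with capture by oxygen nucleophiles, and the dehydrogenative lactonisation of 2-styrylbenzoic acids to enol lactones. The butenolide ring closes in the 5-exo-trig mode (carboxylate oxygen onto C4 of the C4=C5 bond of the acid). No stereocentre survives (C5 of 14 is transient), and the Z geometry of the exocyclic alkene is set under thermodynamic control in the tautomerisation, ring A turning away from ring B and the push-pull phenolate allowing equilibration. The step needs chemoselectivity between the two phenols and regioselectivity for the five-membered ring: oxidation of the ring B phenol would place charge on C2 next to the carboxylate where no ring can close, both ortho positions of each phenol are blocked by bromine, the only nucleophile within reach of C4 is the carboxylate held cis by the C2=C3 geometry, and six-membered closure at C5 of the acid is not on the oxidative path. Dilution, weakly nucleophilic HFIP and a charge limited to about 2 F/mol are chosen to suppress radical dimerisation, solvent capture and over-oxidation of the product.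

**Compound list**

1 | 1-(3,5-dibromo-4-hydroxyphenyl)ethan-1-one | CC(=O)c1cc(Br)c(O)c(Br)c1 | starting material
2 | 1-[3,5-dibromo-4-(methoxymethoxy)phenyl]ethan-1-one | CC(=O)c1cc(Br)c(OCOC)c(Br)c1 | intermediate
3 | triethyl phosphonoacetate | CCOC(=O)CP(=O)(OCC)OCC | starting material
4 | sodium salt of the triethyl phosphonoacetate carbanion (formed in the flask) | [Na+].CCOC(=O)[CH-]P(=O)(OCC)OCC | intermediate
5 | ethyl (2E)-3-[3,5-dibromo-4-(methoxymethoxy)phenyl]but-2-enoate | CCOC(=O)/C=C(\C)c1cc(Br)c(OCOC)c(Br)c1 | intermediate
6 | 3,5-dibromo-4-hydroxybenzaldehyde | O=Cc1cc(Br)c(O)c(Br)c1 | starting material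
7 | 3,5-dibromo-4-(methoxymethoxy)benzaldehyde | O=Cc1cc(Br)c(OCOC)c(Br)c1 | intermediate
8 | lithium dienolate of 5, lithium 1-ethoxy-3-aryl-buta-1,3-dien-1-olate (formed in the flask) | [Li+].CCOC([O-])=CC(=C)c1cc(Br)c(OCOC)c(Br)c1 | intermediate
9 | lithium aldolate, ethyl (2E)-3,5-bis[3,5-dibromo-4-(methoxymethoxy)phenyl]-5-oxidopent-2-enoate, ester and CH2 cis, racemic (formed in the flask) | [Li+].CCOC(=O)/C=C(\CC([O-])c1cc(Br)c(OCOC)c(Br)c1)c1cc(Br)c(OCOC)c(Br)c1 | intermediate
10 | rac-4,6-bis[3,5-dibromo-4-(methoxymethoxy)phenyl]-5,6-dihydro-2H-pyran-2-one | O=C1C=C(c2cc(Br)c(OCOC)c(Br)c2)CC(c2cc(Br)c(OCOC)c(Br)c2)O1 | intermediate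
11 | rac-4,6-bis(3,5-dibromo-4-hydroxyphenyl)-5,6-dihydro-2H-pyran-2-one | O=C1C=C(c2cc(Br)c(O)c(Br)c2)CC(c2cc(Br)c(O)c(Br)c2)O1 | intermediate
12 | tripotassium salt of 13 (formed in the flask) | [K+].[K+].[K+].[O-]C(=O)/C=C(\C=C\c1cc(Br)c([O-])c(Br)c1)c1cc(Br)c([O-])c(Br)c1 | intermediate
13 | (2E,4E)-3,5-bis(3,5-dibromo-4-hydroxyphenyl)penta-2,4-dienoic acid (carboxyl and styryl group cis) | OC(=O)/C=C(\C=C\c1cc(Br)c(O)c(Br)c1)c1cc(Br)c(O)c(Br)c1 | intermediate
14 | rac-4-(3,5-dibromo-4-hydroxyphenyl)-5-[(3,5-dibromo-4-oxocyclohexa-2,5-dien-1-ylidene)methyl]furan-2(5H)-one (formed in the flask) | O=C1C=C(c2cc(Br)c(O)c(Br)c2)C(C=C2C=C(Br)C(=O)C(Br)=C2)O1 | intermediate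
15 | rubrolide A, (5Z)-4-(3,5-dibromo-4-hydroxyphenyl)-5-(3,5-dibromo-4-hydroxybenzylidene)furan-2(5H)-one | O=C1C=C(c2cc(Br)c(O)c(Br)c2)/C(=C/c2cc(Br)c(O)c(Br)c2)O1 | target

**Step count**

Total steps: 7. Longest linear sequence: 6 (steps 1, 2, 4, 5, 6, 7).

**Steps most likely to fail**

1. Step 7 (proposed new method). What may go wrong: coupling of phenoxyl radicals between two molecules, further oxidation of the product phenol, or fouling of the anode, in place of clean intramolecular capture. The fallback uses known halolactonisation and dehydrohalogenation of a 2,4-dienoic acid. It sets out from 10 and returns at 15. Lactone 10 is opened with KOtBu in THF to (2E,4E)-3,5-bis[3,5-dibromo-4-(methoxymethoxy)phenyl]penta-2,4-dienoic acid F1. Iodolactonisation (I2, NaHCO3, MeCN, 0 °C, dark) should close the same O–C bond in the 5-exo mode to rac-4-[3,5-dibromo-4-(methoxymethoxy)phenyl]-5-{[3,5-dibromo-4-(methoxymethoxy)phenyl](iodo)methyl}furan-2(5H)-one F2. DBU in CH2Cl2 removes HI to give the bis-MOM ether of rubrolide A F3, with the Z isomer expected as the stable one. Aqueous HCl in THF then frees both phenols to give 15.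

2. Step 4. What may go wrong: addition through the α-carbon of the dienolate without reversion, or premature eliminative opening of the lactone by the ethoxide set free. The fallback builds the lactone by an intramolecular olefination instead. It sets out from 2 and 7 and returns at 10. The lithium enolate of 2 (LiN(iPr)2, THF, −78 °C) adds to 7 to give rac-1,3-bis[3,5-dibromo-4-(methoxymethoxy)phenyl]-3-hydroxypropan-1-one F4. Esterification with diethylphosphonoacetic acid (DCC, DMAP, CH2Cl2) gives the phosphonoacetate ester F5. Intramolecular Horner–Wadsworth–Emmons reaction (LiCl, iPr2NEt, MeCN) closes the ring to 10 with the cis alkene enforced by the ring.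

3. Step 2. What may go wrong: slow addition of the phosphonate carbanion to a methyl ketone with competing enolisation, so that conversion stays incomplete. The fallback replaces olefination by addition and dehydration. It sets out from 2 and returns at 5. A Reformatsky reaction (Zn, ethyl bromoacetate, THF, reflux) gives ethyl rac-3-[3,5-dibromo-4-(methoxymethoxy)phenyl]-3-hydroxybutanoate F6. Dehydration with POCl3 in pyridine gives 5; any β,γ-unsaturated isomer formed alongside is acceptable because it gives the same dienolate 8.

**Further compounds**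

F1 | step 7 | (2E,4E)-3,5-bis[3,5-dibromo-4-(methoxymethoxy)phenyl]penta-2,4-dienoic acid | OC(=O)/C=C(\C=C\c1cc(Br)c(OCOC)c(Br)c1)c1cc(Br)c(OCOC)c(Br)c1
F2 | step 7 | rac-4-[3,5-dibromo-4-(methoxymethoxy)phenyl]-5-{[3,5-dibromo-4-(methoxymethoxy)phenyl](iodo)methyl}furan-2(5H)-one | O=C1C=C(c2cc(Br)c(OCOC)c(Br)c2)C(C(I)c2cc(Br)c(OCOC)c(Br)c2)O1
F3 | step 7 | (5Z)-4-[3,5-dibromo-4-(methoxymethoxy)phenyl]-5-{[3,5-dibromo-4-(methoxymethoxy)phenyl]methylidene}furan-2(5H)-one | O=C1C=C(c2cc(Br)c(OCOC)c(Br)c2)/C(=C/c2cc(Br)c(OCOC)c(Br)c2)O1
F4 | step 4 | rac-1,3-bis[3,5-dibromo-4-(methoxymethoxy)phenyl]-3-hydroxypropan-1-one | O=C(CC(O)c1cc(Br)c(OCOC)c(Br)c1)c1cc(Br)c(OCOC)c(Br)c1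
F5 | step 4 | rac-1,3-bis[3,5-dibromo-4-(methoxymethoxy)phenyl]-3-oxopropyl 2-(diethoxyphosphoryl)acetate | CCOP(=O)(CC(=O)OC(CC(=O)c1cc(Br)c(OCOC)c(Br)c1)c1cc(Br)c(OCOC)c(Br)c1)OCC
F6 | step 2 | ethyl rac-3-[3,5-dibromo-4-(methoxymethoxy)phenyl]-3-hydroxybutanoate | CCOC(=O)CC(C)(O)c1cc(Br)c(OCOC)c(Br)c1
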